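# Proposed synthesis of (−)-7-N-methyldibromophakellin: pyrrole ring A built last on a tricyclic glycine lactam

## Analysis of the target

The target is a compact tetracycle in which a 2,3-dibromopyrrole (ring A: N1, C2, C3, C4, C5) is fused through N1 and C5 to a pyrazinone (ring B: N1, C5, C15, N14, C10, C6), which shares N14–C10 with a pyrrolidine (ring C: C10, C11, C12, C13, N14) and C6–C10 with a cyclic N7-methylguanidine (ring D: C6, N7, C8, N9, C10). There are two adjacent stereocentres: C10 (R), a fully substituted aminal carbon bonded to N9, N14, C11 and C6 and common to rings B, C and D, and C6 (S), an aminal methine between pyrrole N1 and N7. Rings B and D can only be cis-fused across C6–C10, so the configuration at C6 follows from that at C10 and only one absolute configuration has to be controlled. The sensitive groups are the two aminal carbons, the basic and very polar 2-aminoimidazoline, and the two pyrrole bromines, which do not tolerate catalytic hydrogenation or strong reductants. The synthesis is hard for two reasons: the crowded C10 with its two nitrogen substituents must be made in one absolute sense, and the C6–N1 bond is awkward to form from a pyrrole, because a 2-acylpyrrole is an ambident nucleophile whose free carbon C4 can reach C6 through a six-membered ring just as N1 can. The plan rests on one structural feature: ring A is joined to the rest only through N1 (to C6) and C5 (to the lactam carbonyl C15), so that without ring A the unit N1–C5–C15 is simply a glycine amide. Its amine nitrogen forms the C6 aminal without any carbon competitor, and ring A is then built last from N1, the lactam methylene C5 and a three-carbon dialdehyde that already carries the C3 bromine.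

## Retrosynthetic reasoning

**Guanidine from urea (19 ⇒ 18 ⇒ 17).** The exocyclic C8–N bond is cut first. A urea at C8 is neutral and survives hydride, acid, base and bromination, whereas a free 2-aminoimidazoline would interfere with every acid- or base-mediated step. The forward steps must activate the urea oxygen of 17 selectively as the isourea 18 and then exchange the ethoxy group for an amino group.

**C2–Br (17 ⇒ 16).** The bromine next to N1 is removed. The three-carbon reagent used for ring A can carry only one bromine, on its central carbon, which becomes C3. The remaining α-position C2 of 16 is the most reactive site of the pyrrole, so the second bromine comes by electrophilic substitution.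

**Ring A (16 ⇒ 12 + 13).** The bonds N1–C2 and C4–C5 are cut. This is the key disconnection: it turns the pyrrole nitrogen into the secondary amine of the tricyclic glycine lactam 12, and the bond C6–N1 becomes an ordinary amine-derived aminal. The nitrogen-versus-carbon question disappears, the bromine position is fixed by the symmetrical reagent 13, and no oxidant is needed. The forward reaction must condense N1 with 13, enolise a lactam methylene, close the ring on the second formyl group and aromatise, all without damage to the C6 aminal.

**C6–N1 (12 ⇒ 11 ⇒ 10).** The aminal bond is cut to a primary amine and a C6 carbinol on the urea nitrogen N7 (compound 11), whose amine is masked as the benzyl carbamate in 10. The closure can only give the cis-fused rings B and D, so C10 controls C6.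

**Oxidation level of C6 (10 ⇒ 9).** The carbinol is traced back to the imide-type carbonyl of the spiro hydantoin 9. This carbonyl has a second role earlier, because it makes C10–H acidic.

**Ring C and the C10 stereocentre (9 ⇒ 8 ⇒ 7 ⇒ 5 + 6).** The C13 hydroxyl is restored (8), then N14–C13 and C10–C11 are cut, which leads to acrolein 6 as the unit C11–C13 and to the 5-amidohydantoin 5. The forward reaction sets C10 by a face-selective conjugate addition of a prochiral enolate under a chiral bifunctional base. The tert-butoxycarbonyl group on N9 of 5 ensures that only N14 can close on the aldehyde of 7.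

**N9 protection, C10–N14 and C10–Br (5 ⇒ 4 ⇒ 2 + 3; 2 ⇒ 1).** Removal of the N9 carbamate gives 4, which is cut at C10–N14 into the bromohydantoin 2 and the glycinamide 3; 2 comes from 3-methylhydantoin 1. The benzyl carbamate in 3 is chosen because it is orthogonal to the N9 protecting group: acid frees N9 while N1 stays masked until C6 has been reduced. A free N1 amine next to the C6 imide carbonyl would acylate itself, and the benzyl carbamate is later removed by hydrogenolysis before any bromine is in the molecule.

## Alternatives that were turned down

**Alternative 1:** Rings B and C are assembled at the quaternary carbon by a three-component Ugi–Joullié reaction. The cyclic ketimine methyl 1-pyrroline-2-carboxylate A1, methyl isocyanide A2 and 4,5-dibromo-1H-pyrrole-2-carboxylic acid A3 combine under a chiral Brønsted acid; the isocyanide carbon adds to the ketiminium carbon (C10–C6) and Mumm acyl transfer forms N14–C15, giving the diamide ester A4.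
- For it: the convergence is better than in the chosen route, since one step brings together the pyrrolidine, N7 with its methyl group and the intact dibromopyrrole.
- Against it: A4 carries an ester carbon on C10 where N9 must stand. A carbon-to-nitrogen exchange by hydrolysis and Curtius rearrangement is needed at a fully substituted centre, and the intermediate acid is an N-acylaminomalonic half-amide that decarboxylates easily, which would destroy C10.
- Against it: enantiocontrol of isocyanide addition to an ester-substituted ketiminium ion, where the two carbonyl substituents on C10 are of similar size, is much less secure than for aldimines.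
- Against it: C6 must still be reduced and closed onto the pyrrole, with N1 competing against C4.
- Comparison: the alternative is shorter up to A4, but the chosen strategy offers a C10 that carries both nitrogens from the start and a C6–N1 bond made by an amine.

**Alternative 2:** The pyrrole is carried from the start. The N9-Boc 5-(4,5-dibromopyrrole-2-carboxamido)-3-methylhydantoin A5 adds through C10 to acrolein 6 under a cinchona amine–squaramide catalyst and the amide N14–H closes on the aldehyde, giving the spiro hemiaminal A6. Deoxygenation, C6 reduction, acyliminium closure by the pyrrole and the urea-to-guanidine exchange would follow.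
- For it: this is the shortest plan and clearly stronger in step economy. It uses the same type of annulation as step 4 of the chosen route and saves the steps spent there on building and brominating ring A.
- Against it: the final C6–N1 closure asks the weakly nucleophilic nitrogen of an acylated dibromopyrrole to attack an acyliminium ion next to the quaternary C10, while C4 can attack through an equally favourable six-membered ring.
- Against it: the acidic pyrrole N–H is a second donor in the conjugate addition and competes for the basic site of the catalyst, and the bromines are present during the reductive steps.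
- Comparison: the chosen strategy accepts a longer sequence in exchange for unambiguous C6–N1 connectivity and a bromine-free molecule during hydrogenolysis.

**Alternative 3:** C6 serves as an aldehyde linchpin. The primary alcohol A7, whose quaternary C10 comes from the chiral pool by self-regeneration of a stereocentre, is oxidised to the aldehyde A8. Under strong acid A8 condenses with the N7–H of the methylurea and with pyrrole N1–H, closing rings D and B at once to give 7-N-methyldibromophakellstatin A9, which is identical with 17.
- For it: one step closes two rings with C6 under thermodynamic control, and the absolute configuration needs no asymmetric catalysis. On that point it is stronger than the chosen route.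
- Against it: A7 needs N9, N14 and a one-carbon arm on the same carbon, so nitrogen must be introduced at a fully substituted centre, which costs many linear steps.
- Against it: A8 is an α,α-diamino aldehyde that can lose its urea by elimination, and the second condensation again meets the N1-versus-C4 ambiguity.
- Comparison: the chosen route reaches the same compound 17 with the C6–N1 bond beyond doubt, at the price of relying on a catalytic asymmetric annulation.

Key step: step 8

## Assumptions and conventions

- Assumption on the chemistry: the quinine-derived squaramide catalyst of step 4 is taken to give the C10 configuration of the target. If the opposite sense is found, the quinidine-derived pseudoenantiomer is used with nothing else changed.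
- Atom labels (N1 to C15) follow the numbering of the target throughout. Where a CIP descriptor changes between intermediates without a reaction at that centre, only the substituent priorities have changed.

## Route

Step 1
Reactants: 1 3-methylhydantoin
Product: 2 5-bromo-3-methylhydantoin (racemic; used crude)
Conditions: Br2 (1.05 equiv), AcOH, 80 °C; evaporate with toluene
Reagents that add atoms: bromine, BrBr
Why: Acid-catalysed enol bromination at C5 of the hydantoin (the future C10), the only enolisable carbon; the moisture-sensitive α-bromo amide is carried on directly.

Step 2
Reactants: 2 5-bromo-3-methylhydantoin; 3 N-(benzyloxycarbonyl)glycinamide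
Product: 4 5-[N-(benzyloxycarbonyl)glycylamino]-3-methylhydantoin (racemic)
Conditions: iPr2NEt (1.5 equiv), MeCN, 0 °C → rt
Reagents that add atoms: none
Why: Amidoalkylation: bromide leaves C10 with the help of N9 to give an N-acyliminium ion, which the primary amide nitrogen captures to form C10–N14; this is the classical substitution of 5-halohydantoins by ureas and amides.

Step 3
Reactants: 4 5-[N-(benzyloxycarbonyl)glycylamino]-3-methylhydantoin
Product: 5 tert-butyl 5-[N-(benzyloxycarbonyl)glycylamino]-3-methyl-2,4-dioxoimidazolidine-1-carboxylate (racemic; Boc on N9)
Conditions: Boc2O (1.1 equiv), DMAP (5 mol%), MeCN, 0 °C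
Reagents that add atoms: di-tert-butyl dicarbonate, CC(C)(C)OC(=O)OC(=O)OC(C)(C)C
Why: DMAP-catalysed N-acylation should favour the ring N9–H, which is the most acidic N–H and is held cisoid like a lactam, over the hindered acyclic amide N14–H; blocking N9 leaves N14 as the only nitrogen able to close on the aldehyde in step 4 and raises the acidity of C10–H.

Step 4
Reactants: 5 tert-butyl 5-[N-(benzyloxycarbonyl)glycylamino]-3-methyl-2,4-dioxoimidazolidine-1-carboxylate; 6 acrolein
Product: 8 spiro hemiaminal tert-butyl (5S)-6-[N-(benzyloxycarbonyl)glycyl]-7-hydroxy-3-methyl-2,4-dioxo-1,3,6-triazaspiro[4.4]nonane-1-carboxylate (both C7 epimers), via Michael aldehyde 7 (not isolated)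
Conditions: quinine-derived squaramide catalyst (3-[3,5-bis(trifluoromethyl)anilino]-4-[(9-deoxy-epi-quinin-9-yl)amino]cyclobut-3-ene-1,2-dione, 10 mol%), 6 (1.5 equiv), CH2Cl2, −30 °C
Reagents that add atoms: none
Why: Proposed new method: the quinuclidine nitrogen of the catalyst removes the C10–H of 5, which is flanked by two acylated nitrogens and the C6 carbonyl, the squaramide N–H pair binds the enolate, and the ammonium ion delivers acrolein to one enolate face, so C10–C11 forms with C10 set by the catalyst; N14–H then adds to the aldehyde of 7 (5-exo-trig) to give the hemiaminal. The closest known reactions are the amine–hydrogen-bond-donor catalysed conjugate additions of α-substituted cyanoacetates, azlactones and related amino-acid-derived heterocycles to enals and enones, and the base-mediated annulation of acylaminomalonates with acrolein to 5-hydroxypyrrolidines.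

Step 5
Reactants: 8 spiro hemiaminal
Product: 9 (5R)-6-[N-(benzyloxycarbonyl)glycyl]-3-methyl-1,3,6-triazaspiro[4.4]nonane-2,4-dione
Conditions: Et3SiH (5 equiv), CF3CO2H/CH2Cl2 (1:3), 0 °C → rt
Reagents that add atoms: none
Why: Ionic hydrogenation: acid ionises the C13 hemiaminal to the N14-acyliminium ion and the silane reduces it irreversibly, after which C10 can no longer be lost by retro-Michael cleavage; the same acid removes the N9-Boc group, whose task ended with step 4, while the benzyl carbamate survives. The descriptor at C10 changes from S to R through the loss of the Boc group only.

Step 6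
Reactants: 9 (5R)-6-[N-(benzyloxycarbonyl)glycyl]-3-methyl-1,3,6-triazaspiro[4.4]nonane-2,4-dione
Product: 10 (5R)-6-[N-(benzyloxycarbonyl)glycyl]-4-hydroxy-3-methyl-1,3,6-triazaspiro[4.4]nonan-2-one (both C4 epimers; C4 of this name is C6 of the target)
Conditions: NaBH4 (4 equiv), MeOH/THF (1:1), 0 °C → rt
Reagents that add atoms: none
Why: Partial reduction of an imide-type carbonyl: in a 3-alkylhydantoin the C4 carbonyl (C6 of the target) is the electrophilic one, while the urea carbonyl C8, the amide C15 and the carbamate are inert to borohydride; the protic medium traps the hydroxy urea before it can open and be reduced further. The carbinol epimers are both used, since C6 is ionised in step 7.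

Step 7
Reactants: 10 (5R)-6-[N-(benzyloxycarbonyl)glycyl]-4-hydroxy-3-methyl-1,3,6-triazaspiro[4.4]nonan-2-one
Product: 12 tricyclic glycine lactam (6R,10R; rings B C D of the target with a C8 carbonyl; N1–H free; C5 a methylene), via amino carbinol 11 (not isolated)
Conditions: H2 (1 atm), 10% Pd/C, MeOH, rt; filter, evaporate; AcOH, 50 °C; aq. NaHCO3 work-up
Reagents that add atoms: none
Why: Hydrogenolysis of the benzyl carbamate frees the primary amine of 11; acid then ionises the C6 carbinol to the N7-acyliminium ion, which N1 captures in a 6-exo-trig closure (intramolecular amidoalkylation to the aminal). C6 is set by C10, because the tether N14–C15–C5–N1 can reach C6 only on the face that gives the cis-fused rings B and D, and since the closure is reversible this is also the thermodynamic product.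

Step 8
Reactants: 12 tricyclic glycine lactam; 13 bromomalonaldehyde
Product: 16 monobromo cyclic urea tetracycle (6R,10R; bromine on C3; C2–H), via enaminal 14 (not isolated), via aldol adduct 15 (not isolated)
Conditions: a) 13 (1.2 equiv), 4 Å molecular sieves, EtOH, 25 → 40 °C; evaporate; b) KOtBu (3 equiv), THF, 0 °C → rt; AcOH quench
Reagents that add atoms: none
Why: Proposed new method: the only basic nitrogen, N1, condenses with the enol form of 13 to the vinylogous formamide 14 (N1–C2), which also turns N1 into a non-basic acyl-type nitrogen and so locks the C6 aminal. KOtBu first removes the urea N9–H and then, reversibly, a proton from C5, the sole enolisable carbon, whose acidity is raised by the lactam carbonyl and the now electron-poor N1; the lactam enolate attacks the remaining formyl group (C5–C4) in a 5-(enolexo)-exo-trig aldol closure of ring A to give 15. Loss of hydroxide from C4, pushed by the N1–C2=C3 enamine, and loss of the C5 proton aromatise the ring without an oxidant, which makes the sequence irreversible and draws the unfavourable enolate equilibrium forward. The closest known reaction is the condensation of N-alkylglycine esters with 2-substituted malonaldehydes or their vinamidinium salts followed by base-induced closure to pyrrole-2-carboxylates; new here is that the carbon acid is a lactam methylene and not an ester. No lasting stereocentre is formed (C4 and C5 end as sp2 carbons), and C6 and C10 are not touched. Only chemoselectivity is needed: nitrogen versus carbon is decided before a pyrrole exists, because N1 is an amine and C5 has no nucleophilic rival, and the bromine ends on C3 because it sits on the central carbon of the symmetrical reagent.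

Step 9
Reactants: 16 monobromo cyclic urea tetracycle
Product: 17 7-N-methyldibromophakellstatin (6S,10R; cyclic urea analogue of the target)
Conditions: NBS (1.05 equiv), THF, −20 → 0 °C, dark
Reagents that add atoms: N-bromosuccinimide, O=C1CCC(=O)N1Br
Why: Electrophilic aromatic substitution: in a 4-bromo-2-acylpyrrole the free α-position (C2 here) is the most reactive site, while C4 is a β-position next to the acyl-bearing carbon. The descriptor at C6 changes from R to S through the new bromine only.

Step 10
Reactants: 17 7-N-methyldibromophakellstatin
Product: 18 O-ethyl isourea (6S,10R; C8 carries OEt and is double-bonded to N9)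
Conditions: Et3OBF4 (3 equiv), CH2Cl2, rt; aq. NaHCO3 work-up
Reagents that add atoms: triethyloxonium tetrafluoroborate, CC[O+](CC)CC.F[B-](F)(F)F
Why: Meerwein O-alkylation of a urea: the urea oxygen, fed by two nitrogen lone pairs, is the most nucleophilic oxygen of 17, the lactam oxygen being attached to an electron-poor dibromopyrrole; loss of the N9 proton on work-up gives the neutral 2-ethoxyimidazoline.

Step 11
Reactants: 18 O-ethyl isourea
Product: 19 (−)-7-N-methyldibromophakellin (6S,10R)
Conditions: NH3 (7 M in MeOH), NH4Cl (2 equiv), sealed tube, 80 °C; aq. Na2CO3 work-up
Reagents that add atoms: ammonia, N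
Why: Addition–elimination at the isourea carbon C8: ammonia adds to the protonated isourea and ethanol leaves, giving the cyclic guanidine; C6 and C10 take no part and the pyrrole bromines are inert to ammonia under these conditions.

## Compound list

1 | 3-methylhydantoin (3-methylimidazolidine-2,4-dione) | CN1C(=O)CNC1=O | starting material
2 | 5-bromo-3-methylhydantoin (racemic) | CN1C(=O)C(Br)NC1=O | intermediate
3 | N-(benzyloxycarbonyl)glycinamide (benzyl N-(2-amino-2-oxoethyl)carbamate) | NC(=O)CNC(=O)OCc1ccccc1 | starting material
4 | 5-[N-(benzyloxycarbonyl)glycylamino]-3-methylhydantoin (racemic) | CN1C(=O)C(NC(=O)CNC(=O)OCc2ccccc2)NC1=O | intermediate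
5 | tert-butyl 5-[N-(benzyloxycarbonyl)glycylamino]-3-methyl-2,4-dioxoimidazolidine-1-carboxylate (racemic; Boc on N9) | CN1C(=O)C(NC(=O)CNC(=O)OCc2ccccc2)N(C(=O)OC(C)(C)C)C1=O | intermediate
6 | acrolein (prop-2-enal) | C=CC=O | starting material
7 | Michael aldehyde: tert-butyl (5S)-5-[N-(benzyloxycarbonyl)glycylamino]-3-methyl-2,4-dioxo-5-(3-oxopropyl)imidazolidine-1-carboxylate (formed in the flask, not isolated) | CN1C(=O)[C@@](CCC=O)(NC(=O)CNC(=O)OCc2ccccc2)N(C(=O)OC(C)(C)C)C1=O | intermediate
8 | spiro hemiaminal: tert-butyl (5S)-6-[N-(benzyloxycarbonyl)glycyl]-7-hydroxy-3-methyl-2,4-dioxo-1,3,6-triazaspiro[4.4]nonane-1-carboxylate (both C7 epimers) | CN1C(=O)N(C(=O)OC(C)(C)C)[C@@]2(CCC(O)N2C(=O)CNC(=O)OCc2ccccc2)C1=O | intermediate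
9 | (5R)-6-[N-(benzyloxycarbonyl)glycyl]-3-methyl-1,3,6-triazaspiro[4.4]nonane-2,4-dione | CN1C(=O)N[C@@]2(CCCN2C(=O)CNC(=O)OCc2ccccc2)C1=O | intermediate
10 | (5R)-6-[N-(benzyloxycarbonyl)glycyl]-4-hydroxy-3-methyl-1,3,6-triazaspiro[4.4]nonan-2-one (both C4 epimers) | CN1C(=O)N[C@@]2(CCCN2C(=O)CNC(=O)OCc2ccccc2)C1O | intermediate
11 | amino carbinol: (5R)-6-glycyl-4-hydroxy-3-methyl-1,3,6-triazaspiro[4.4]nonan-2-one (formed in the flask, not isolated) | CN1C(=O)N[C@@]2(CCCN2C(=O)CN)C1O | intermediate
12 | tricyclic glycine lactam, (6R,10R): rings B, C and D of the target with C8 as a urea carbonyl, N1–H free and C5 a methylene | CN1C(=O)N[C@]23CCCN2C(=O)CN[C@H]13 | intermediate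
13 | bromomalonaldehyde (2-bromopropanedial) | O=CC(Br)C=O | starting material
14 | enaminal, (6R,10R): N1-(2-bromo-3-oxoprop-1-enyl) derivative of 12 (formed in the flask, not isolated) | CN1C(=O)N[C@]23CCCN2C(=O)CN(C=C(Br)C=O)[C@H]13 | intermediate
15 | aldol adduct, (6R,10R): 3-bromo-4-hydroxy-4,5-dihydro ring A (C4 and C5 unassigned; formed in the flask, not isolated) | CN1C(=O)N[C@]23CCCN2C(=O)C2C(O)C(Br)=CN2[C@H]13 | intermediate
16 | monobromo cyclic urea tetracycle, (6R,10R): 17 without the C2 bromine | CN1C(=O)N[C@]23CCCN2C(=O)c2cc(Br)cn2[C@H]13 | intermediate
17 | 7-N-methyldibromophakellstatin, (6S,10R) | CN1C(=O)N[C@]23CCCN2C(=O)c2cc(Br)c(Br)n2[C@H]13 | intermediate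
18 | O-ethyl isourea, (6S,10R): 8-ethoxy compound with the C8=N9 double bond | CN1C(OCC)=N[C@]23CCCN2C(=O)c2cc(Br)c(Br)n2[C@H]13 | intermediate
19 | (−)-7-N-methyldibromophakellin, (6S,10R) | CN1C(N)=N[C@]23CCCN2C(=O)c2cc(Br)c(Br)n2[C@H]13 | target

## Step count and least certain steps

Total step count: 11. Longest linear sequence: 11 steps (1 → 19); compounds 3, 6 and 13 are commercial and enter directly.

**Step 8 (key step, proposed as a new method).** The most likely failure is that the lactam C5–H is removed too slowly, so that base-induced breakdown of the bromo-enal (alkoxide attack at the formyl group with deformylation, or loss of bromide) wins. A second risk is opening of the C6 aminal before N1 is acylated, which would send the condensation down a wrong sequence.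
Fallback (known chemistry; C5 is made nucleophilic through an iminium ion instead of an enolate). It sets out from 12 and returns at 17. Heating 12 with paraformaldehyde and (E)-1,2-bis(phenylsulfonyl)ethene in toluene at 110 °C forms the N1-methyleneiminium ion. Its C5–H, now α to both the iminium and the lactam carbonyl, is lost to give an amide-stabilised azomethine ylide, and [3+2] cycloaddition gives the 3,4-bis(phenylsulfonyl)pyrrolidine cycloadduct F1, in which C2 comes from formaldehyde and C3 and C4 from the alkene. DBU in THF removes two molecules of benzenesulfinic acid and gives the unbrominated pyrrole 7-N-methylphakellstatin F2. NBS (2.1 equiv, THF, 0 °C) then brominates both positions remote from C5, the established pattern for pyrrole-2-carbonyl compounds, to give 17. Iminium-route ylides of secondary α-amino carbonyl compounds, the bis-sulfone as an acetylene equivalent and the dibromination are all established reactions.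

**Step 4 (proposed as a new method).** The risks are poor facial selectivity at the prochiral C10 enolate, erosion of the enantiomeric purity by reversible Michael addition before the hemiaminal is reduced, and consumption of acrolein by aza-Michael addition or polymerisation.
Fallback (known chemistry; resolution in place of asymmetric catalysis). It sets out from 5 and returns at 9. DABCO (10 mol%) in CH2Cl2 promotes the same conjugate addition and hemiaminal closure without stereocontrol, as in the classical annulation of acylamino C–H acids with acrolein, giving the racemic spiro hemiaminal F3. Et3SiH in CF3CO2H/CH2Cl2 gives the racemic spiro hydantoin F4, which is resolved by preparative chromatography on a chiral stationary phase (amylose tris(3,5-dimethylphenylcarbamate), supercritical CO2/MeOH) to give 9. Half of the material is lost, but no new asymmetric reaction is needed.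

**Step 3.** The risk is loss of site selectivity in the N-acylation: the carbamate N–H or the amide N14–H may be acylated in competition with N9–H, and a Boc group on N14 would block the annulation.
Fallback (the order of protection and C–N bond formation is reversed). It sets out from 1 and returns at 5. Compound 1 has a single N–H, so Boc2O/DMAP gives 1-Boc-3-methylhydantoin F5 without any selectivity question. Radical bromination (NBS, AIBN, PhCF3, 80 °C) at the captodative C5–H gives 1-Boc-5-bromo-3-methylhydantoin F6. AgOTf with 2,6-lutidine in CH2Cl2 at −20 °C abstracts the bromide and amide 3 is introduced at C5, giving 5.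

**Step 7.** Two processes threaten this step. If the aminal closes and reopens while H2 and Pd/C are still present, the transient C6=N1 iminium ion may be hydrogenated. The aminal with a basic N1–H may also open or hydrolyse during isolation.
Fallback (N1 is acylated before it is attached to C6). It sets out from 10 and returns at 14. After the hydrogenolysis the crude amino carbinol 11 is not cyclised but condensed at once with 13 (EtOH, rt) to the open-chain N–H vinylogous formamide F7. CF3CO2H in CH2Cl2 then ionises the C6 carbinol and the vinylogous formamide N–H, an amide-type nucleophile, closes ring B on the N-acyliminium ion, as in the usual aminal synthesis from amides. This gives 14, which enters stage b) of step 8. In this order a basic amine never sits on the aminal carbon.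

**Step 10.** The risk is competing O-ethylation of the lactam oxygen on C15, with ring opening on work-up, or incomplete alkylation of the hindered urea.
Fallback (activation through a chloride in place of an O-alkyl group). It sets out from 17 and returns at 19 without passing through 18. POCl3 (neat, 70 °C) converts the urea into the 2-chloroamidine F8; any chloroiminium ion formed at the tertiary lactam reverts to the lactam on cold aqueous NaHCO3 work-up. NH3 in MeOH then displaces chloride to give 19.

## Further compounds

F1 | step 8 | 3,4-bis(phenylsulfonyl)pyrrolidine cycloadduct on 12, (6R,10R), ring A saturated with C2 as CH2 | CN1C(=O)N[C@]23CCCN2C(=O)C2C(S(=O)(=O)c4ccccc4)C(S(=O)(=O)c4ccccc4)CN2[C@H]13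
F2 | step 8 | 7-N-methylphakellstatin, (6R,10R), unbrominated pyrrole | CN1C(=O)N[C@]23CCCN2C(=O)c2cccn2[C@H]13
F3 | step 4 | racemic spiro hemiaminal (racemate of 8) | CN1C(=O)N(C(=O)OC(C)(C)C)C2(CCC(O)N2C(=O)CNC(=O)OCc2ccccc2)C1=O
F4 | step 4 | racemic 6-[N-(benzyloxycarbonyl)glycyl]-3-methyl-1,3,6-triazaspiro[4.4]nonane-2,4-dione (racemate of 9) | CN1C(=O)NC2(CCCN2C(=O)CNC(=O)OCc2ccccc2)C1=O
F5 | step 3 | 1-Boc-3-methylhydantoin (tert-butyl 3-methyl-2,4-dioxoimidazolidine-1-carboxylate) | CN1C(=O)CN(C(=O)OC(C)(C)C)C1=O
F6 | step 3 | 1-Boc-5-bromo-3-methylhydantoin (racemic) | CN1C(=O)C(Br)N(C(=O)OC(C)(C)C)C1=O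
F7 | step 7 | open-chain N–H vinylogous formamide: (5R)-6-[N-(2-bromo-3-oxoprop-1-enyl)glycyl]-4-hydroxy-3-methyl-1,3,6-triazaspiro[4.4]nonan-2-one | CN1C(=O)N[C@@]2(CCCN2C(=O)CNC=C(Br)C=O)C1O
F8 | step 10 | 2-chloroamidine, (6S,10S): 8-chloro compound with the C8=N9 double bond | CN1C(Cl)=N[C@]23CCCN2C(=O)c2cc(Br)c(Br)n2[C@H]13
A1 | alternative 1 | methyl 1-pyrroline-2-carboxylate (methyl 3,4-dihydro-2H-pyrrole-5-carboxylate) | COC(=O)C1=NCCC1
A2 | alternative 1 | methyl isocyanide | C[N+]#[C-]
A3 | alternative 1 | 4,5-dibromo-1H-pyrrole-2-carboxylic acid | OC(=O)c1cc(Br)c(Br)[nH]1
A4 | alternative 1 | methyl 1-(4,5-dibromo-1H-pyrrole-2-carbonyl)-2-(methylcarbamoyl)pyrrolidine-2-carboxylate | COC(=O)[C@]1(C(=O)NC)CCCN1C(=O)c1cc(Br)c(Br)[nH]1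
A5 | alternative 2 | N9-Boc 5-(4,5-dibromopyrrole-2-carboxamido)-3-methylhydantoin (racemic) | CN1C(=O)C(NC(=O)c2cc(Br)c(Br)[nH]2)N(C(=O)OC(C)(C)C)C1=O
A6 | alternative 2 | spiro hydantoin hemiaminal carrying the dibromopyrrole amide (both C13 epimers) | CN1C(=O)N(C(=O)OC(C)(C)C)[C@@]2(CCC(O)N2C(=O)c2cc(Br)c(Br)[nH]2)C1=O
A7 | alternative 3 | primary alcohol: 1-(4,5-dibromo-1H-pyrrole-2-carbonyl)-2-(hydroxymethyl)-2-(3-methylureido)pyrrolidine | CNC(=O)N[C@]1(CO)CCCN1C(=O)c1cc(Br)c(Br)[nH]1
A8 | alternative 3 | aldehyde: 1-(4,5-dibromo-1H-pyrrole-2-carbonyl)-2-formyl-2-(3-methylureido)pyrrolidine | CNC(=O)N[C@]1(C=O)CCCN1C(=O)c1cc(Br)c(Br)[nH]1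
A9 | alternative 3 | 7-N-methyldibromophakellstatin (identical with 17) | CN1C(=O)N[C@]23CCCN2C(=O)c2cc(Br)c(Br)n2[C@H]13
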